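**Retrosynthetic overview**
- The only ring, the 28-membered macrocycle, is closed last but one by a radical C8–C9 bond formation: a primary C8 radical (from an iodide) adds endo to a C9=C10–C11 vinyl ketone; a single fluoride deprotection follows.
- The seco iodo-enone comes from esterifying a C3–C8 iodo acid onto the C1 hydroxyl; the enone comes from a C11 Weinreb amide and vinylmagnesium bromide.
- The dienoate is built at C19: trans-selective B-alkyl Suzuki coupling (C19–C20) on a 1,1-dibromodiene, then alkoxycarbonylation of the remaining cis C–Br sets the C18=C19 geometry.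
- Stereocentres: C4/C6 by two Zr-catalysed carboaluminations, C15 by Cu-catalysed SN2' ethylation, C22/C23 by reagent-controlled anti-oxyallylation, C25 and C1 from the chiral pool.

**Assumption/convention:** ring atoms are numbered C1 (O-bearing CH of the hydroxypentanoyl unit), O2, C3 (ester C=O), C4(Me), C5, C6(Me), C7–C10, C11 (ketone), C12–C14, C15(Et), C16=C17, C18=C19(CO2H), C20, C21, C22(OH), C23(OH), C24, C25(OH), C26, N27, C28 (amide C=O). In this numbering the target is 1S,4S,6S,15R,22R,23S,25S, 16E, 18Z (CO2H cis to C17). The catalyst/ligand enantiomers in steps 1, 2, 7 and 14 are assigned from the usual empirical models and should be confirmed on the first intermediates.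

**Iodo acid (C3–C8)**

Step 1
Reactants: 1 tert-butyl(but-3-en-1-yloxy)dimethylsilane; 2 bromoethene
Product: 4 (R)-tert-butyldimethyl[(3-methylhex-5-en-1-yl)oxy]silane, via alkylalane 3 (not isolated)
Conditions: Me3Al, methylaluminoxane (MeAlO)n, (+)-(NMI)2ZrCl2 [(+)-dichlorobis(1-neomenthylindenyl)zirconium] (4 mol %), CH2Cl2, 0 → 23 °C; evaporate; Zn(OTf)2, DMF, 70 °C; then 2, Pd(DPEphos)Cl2 (3 mol %), i-Bu2AlH (6 mol %), DMF, 23 °C
Reagents that add atoms: trimethylaluminium, C[Al](C)C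
Why: Zr-catalysed asymmetric carboalumination (ZACA) adds Me–Al across the terminal alkene under catalyst control (the (+)-catalyst gives the (S)-2-methylalkylalane sense, ca. 80 % ee, fixing C6), and the alane is vinylated in the same pot by Pd-catalysed Negishi-type coupling without touching C6.

Step 2
Reactants: 4 (R)-tert-butyldimethyl[(3-methylhex-5-en-1-yl)oxy]silane
Product: 6 (2S,4R)-6-[(tert-butyldimethylsilyl)oxy]-2,4-dimethylhexan-1-ol, via alkylalane 5 (not isolated)
Conditions: Me3Al, (MeAlO)n, (+)-(NMI)2ZrCl2 (4 mol %), CH2Cl2, 23 °C; then O2 (1 atm), 0 → 23 °C; chromatography removes the anti isomer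
Reagents that add atoms: trimethylaluminium, C[Al](C)C; dioxygen, O=O
Why: a second ZACA with the same catalyst enantiomer sets C4 syn to C6 (ca. 8:1), O2 oxidises the C–Al bond with retention, and removing the minor anti diastereomer raises the ee of the syn alcohol to about 97 % by statistical amplification.

Step 3
Reactants: 6 (2S,4R)-6-[(tert-butyldimethylsilyl)oxy]-2,4-dimethylhexan-1-ol
Product: 7 (2S,4R)-6-[(tert-butyldimethylsilyl)oxy]-2,4-dimethylhexanoic acid
Conditions: TEMPO (20 mol %), PhI(OAc)2 (2.2 equiv), MeCN/H2O 1:1, 23 °C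
Reagents that add atoms: water, O
Why: oxoammonium (TEMPO/PhI(OAc)2) oxidation in aqueous acetonitrile takes the primary alcohol to the acid under near-neutral conditions that keep the TBS ether and do not epimerise C4.

Step 4
Reactants: 7 (2S,4R)-6-[(tert-butyldimethylsilyl)oxy]-2,4-dimethylhexanoic acid
Product: 8 (2S,4R)-6-iodo-2,4-dimethylhexanoic acid
Conditions: NaI, Me3SiCl, MeCN, 23 → 50 °C; aq. Na2S2O3 work-up
Reagents that add atoms: sodium iodide, [Na+].[I-]
Why: Me3SiI generated in situ (Olah conditions) silylates the ether oxygen and iodide displaces at the unhindered primary carbon (SN2), turning the primary silyl ether directly into the iodide while both stereocentres are remote.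

**Dibromodiene (C11–C19)**

Step 5
Reactants: 9 hex-5-enoyl chloride
Product: 10 N-methoxy-N-methylhex-5-enamide
Conditions: MeNH(OMe)·HCl, Et3N, CH2Cl2, 0 °C
Reagents that add atoms: N,O-dimethylhydroxylamine hydrochloride, CNOC.Cl
Why: simple acyl substitution gives the Weinreb amide, which carries C11 through all later organometallic steps and is the latent vinyl ketone.

Step 6
Reactants: 10 N-methoxy-N-methylhex-5-enamide; 11 (E)-1,4-dibromobut-2-ene
Product: 12 (E)-7-bromo-N-methoxy-N-methylhept-5-enamide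
Conditions: 11 (3 equiv), second-generation Hoveyda–Grubbs catalyst RuCl2(H2IMes)(=CH-C6H4-2-O-i-Pr) (2 mol %), CH2Cl2, 40 °C; AgNO3–SiO2 chromatography to ≥97:3 E
Reagents that add atoms: none
Why: olefin cross-metathesis of a terminal alkene with excess symmetrical allylic dibromide gives the E-rich primary allylic bromide needed for the SN2' step.

Step 7
Reactants: 12 (E)-7-bromo-N-methoxy-N-methylhept-5-enamide
Product: 13 (R)-5-ethyl-N-methoxy-N-methylhept-6-enamide
Conditions: EtMgBr (1.2 equiv, slow addition), CuBr·SMe2 (3 mol %), (R,Rp)-Taniaphos (3.6 mol %), CH2Cl2, −78 °C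
Reagents that add atoms: ethylmagnesium bromide, CC[Mg]Br
Why: Cu-catalysed asymmetric allylic alkylation delivers ethyl SN2' to C15, and the (R,Rp) ligand (the one that gives (S)-3-arylbut-1-enes from cinnamyl bromides, which is the same facial sense) sets 15R, while the Weinreb amide is inert to the Grignard reagent at −78 °C.

Step 8
Reactants: 13 (R)-5-ethyl-N-methoxy-N-methylhept-6-enamide; 14 (E)-but-2-enal
Product: 15 (5R,6E)-5-ethyl-N-methoxy-N-methyl-8-oxooct-6-enamide
Conditions: 14 (5 equiv), second-generation Hoveyda–Grubbs catalyst (5 mol %), CH2Cl2, 40 °C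
Reagents that add atoms: none
Why: cross-metathesis of the terminal alkene with excess crotonaldehyde gives the conjugated enal with the thermodynamic 16E geometry and leaves the allylic C15 centre untouched.

Step 9
Reactants: 15 (5R,6E)-5-ethyl-N-methoxy-N-methyl-8-oxooct-6-enamide
Product: 16 (5R,6E)-9,9-dibromo-5-ethyl-N-methoxy-N-methylnona-6,8-dienamide
Conditions: CBr4 (2 equiv), PPh3 (4 equiv), CH2Cl2, 0 °C
Reagents that add atoms: tetrabromomethane, BrC(Br)(Br)Br
Why: Corey–Fuchs (Ramirez) dibromo-olefination converts the aldehyde into the 1,1-dibromodiene, introducing C19 with two differentiable C–Br bonds.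

**Amino-triol unit (C20–C26) and amide**

Step 10
Reactants: 17 (S)-4-chloro-3-hydroxybutanenitrile
Product: 18 (S)-4-azido-3-hydroxybutanenitrile
Conditions: NaN3, DMF, 70 °C (product kept in solution)
Reagents that add atoms: sodium azide, [Na+].[N-]=[N+]=[N-]
Why: SN2 azidation at the primary carbon installs N27 and leaves the C25 stereocentre (from the chiral pool) untouched.

Step 11
Reactants: 18 (S)-4-azido-3-hydroxybutanenitrile
Product: 19 (S)-4-azido-3-[(tert-butyldimethylsilyl)oxy]butanenitrile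
Conditions: TBSCl, imidazole, DMF, 23 °C
Reagents that add atoms: tert-butyldimethylsilyl chloride, CC(C)(C)[Si](C)(C)Cl
Why: standard silylation protects the C25 hydroxyl before hydride reduction.

Step 12
Reactants: 19 (S)-4-azido-3-[(tert-butyldimethylsilyl)oxy]butanenitrile
Product: 20 (S)-4-azido-3-[(tert-butyldimethylsilyl)oxy]butanal
Conditions: i-Bu2AlH (1.1 equiv), CH2Cl2, −78 °C; aq. Rochelle salt
Reagents that add atoms: water, O
Why: partial reduction of the nitrile with diisobutylaluminium hydride stops at the imine stage, which hydrolyses to the C23 aldehyde on work-up, and the azide is inert at −78 °C.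

Step 13
Reactants: 21 allyl(chloro)dimethylsilane
Product: 22 allyl(diisopropylamino)dimethylsilane
Conditions: i-Pr2NH (2.2 equiv), Et2O, 0 → 35 °C
Reagents that add atoms: diisopropylamine, CC(C)NC(C)C
Why: aminolysis of the Si–Cl bond gives the oxidisable aminosilyl group that serves as a masked hydroxyl in the next step.

Step 14
Reactants: 20 (S)-4-azido-3-[(tert-butyldimethylsilyl)oxy]butanal; 22 allyl(diisopropylamino)dimethylsilane
Product: 26 (3R,4S,6S)-7-azido-6-[(tert-butyldimethylsilyl)oxy]hept-1-ene-3,4-diol, via allyllithium 23 (not isolated), via allylborane 24 (not isolated), via borinate adduct 25 (not isolated)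
Conditions: 22, n-BuLi, TMEDA, Et2O, 0 °C; (+)-Ipc2BOMe (from (−)-α-pinene), −78 °C; BF3·OEt2; 20, −78 °C, 4 h; then KF, KHCO3, 30 % H2O2, THF/MeOH, 23 °C
Reagents that add atoms: hydrogen peroxide, OO
Why: Brown-type asymmetric allylboration through a chair transition state, where the (E)-γ-silylallyl unit gives the anti relationship and the (+)-Ipc2B reagent attacks the re face of the aldehyde (23S), followed by Tamao oxidation of C–Si with retention (22R), gives the anti-1,2-diol with reagent control over the remote C25 centre.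

Step 15
Reactants: 26 (3R,4S,6S)-7-azido-6-[(tert-butyldimethylsilyl)oxy]hept-1-ene-3,4-diol
Product: 27 (3R,4S,6S)-7-azido-3,4,6-tris[(tert-butyldimethylsilyl)oxy]hept-1-ene
Conditions: TBSOTf (2.5 equiv), 2,6-lutidine, CH2Cl2, 0 → 23 °C
Reagents that add atoms: tert-butyldimethylsilyl trifluoromethanesulfonate, CC(C)(C)[Si](C)(C)OS(=O)(=O)C(F)(F)F
Why: silyl triflate forces silylation of both hindered vicinal hydroxyls, so the whole triol carries one class of fluoride-labile group.

Step 16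
Reactants: 27 (3R,4S,6S)-7-azido-3,4,6-tris[(tert-butyldimethylsilyl)oxy]hept-1-ene; 28 (S)-2-hydroxypentanoic acid
Product: 30 (2S)-2-hydroxy-N-[(2S,4S,5R)-2,4,5-tris[(tert-butyldimethylsilyl)oxy]hept-6-en-1-yl]pentanamide, via amine 29 (not isolated)
Conditions: PMe3, THF/H2O, 23 °C; concentrate; then 28, EDC·HCl, HOBt, i-Pr2NEt, CH2Cl2, 0 → 23 °C
Reagents that add atoms: none
Why: Staudinger reduction unmasks the primary amine, which is N-acylated chemoselectively by the unprotected α-hydroxy acid under carbodiimide/HOBt coupling, bringing in C1 (S) from the chiral pool without racemisation.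

**Assembly and end game**

Step 17
Reactants: 30 (2S)-2-hydroxy-N-[(2S,4S,5R)-2,4,5-tris[(tert-butyldimethylsilyl)oxy]hept-6-en-1-yl]pentanamide; 16 (5R,6E)-9,9-dibromo-5-ethyl-N-methoxy-N-methylnona-6,8-dienamide
Product: 32 (2S)-N-[(2S,4S,5R,8Z,10E,12R)-8-bromo-2,4,5-tris[(tert-butyldimethylsilyl)oxy]-12-ethyl-16-[methoxy(methyl)amino]-16-oxohexadeca-8,10-dien-1-yl]-2-hydroxypentanamide, via bis-boryl 9-BBN adduct 31 (not isolated)
Conditions: 9-BBN (3 equiv), THF, 23 °C; then H2O, 16 (1.1 equiv), Pd(dppf)Cl2 (10 mol %), AsPh3, Cs2CO3, DMF/THF/H2O, 23 °C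
Reagents that add atoms: none
Why: anti-Markovnikov hydroboration of the terminal vinyl group followed by B-alkyl Suzuki–Miyaura coupling, in which Pd inserts first into the less hindered C–Br bond trans to C17, forms C19–C20 with the chain trans to C17 and leaves the cis bromide in place.

Step 18
Reactants: 32 (Z)-bromodiene from step 17
Product: 33 2-(trimethylsilyl)ethyl (2Z,4E,6R)-6-ethyl-10-[methoxy(methyl)amino]-10-oxo-2-[(3R,4S,6S)-3,4,6-tris[(tert-butyldimethylsilyl)oxy]-7-{[(2S)-2-hydroxypentanoyl]amino}heptyl]deca-2,4-dienoate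
Conditions: CO (1 atm), Me3SiCH2CH2OH (15 equiv), Pd(OAc)2 (10 mol %), Xantphos, Et3N, DMF, 70 °C
Reagents that add atoms: carbon monoxide, [C-]#[O+]; 2-(trimethylsilyl)ethanol, C[Si](C)(C)CCO
Why: Pd-catalysed alkoxycarbonylation of the alkenyl bromide proceeds with retention, so the ester ends up cis to C17 (the 18Z geometry of the target), and it arrives as a fluoride-labile ester.

Step 19
Reactants: 33 Weinreb-amide dienoate from step 18
Product: 34 2-(trimethylsilyl)ethyl (2Z,4E,6R)-6-ethyl-10-oxo-2-[(3R,4S,6S)-3,4,6-tris[(tert-butyldimethylsilyl)oxy]-7-{[(2S)-2-hydroxypentanoyl]amino}heptyl]dodeca-2,4,11-trienoate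
Conditions: CH2=CHMgBr (5 equiv), THF, −40 → 0 °C; inverse quench into cold 1 M HCl
Reagents that add atoms: vinylmagnesium bromide, C=C[Mg]Br
Why: Weinreb ketone synthesis, in which the stable magnesium chelate prevents over-addition and releases the C9=C10–C11 vinyl ketone only on acidic quench, while the hindered conjugated ester is spared and the OH and NH are merely deprotonated.

Step 20
Reactants: 34 vinyl ketone from step 19; 8 (2S,4R)-6-iodo-2,4-dimethylhexanoic acid
Product: 36 2-(trimethylsilyl)ethyl (2Z,4E,6R)-6-ethyl-2-[(3R,4S,6S)-3,4,6-tris[(tert-butyldimethylsilyl)oxy]-7-{[(2S)-2-{[(2S,4R)-6-iodo-2,4-dimethylhexanoyl]oxy}pentanoyl]amino}heptyl]-10-oxododeca-2,4,11-trienoate, via mixed anhydride 35 (not isolated)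
Conditions: 8 (1.5 equiv), 2,4,6-Cl3C6H2COCl, Et3N, THF, 0 °C; then 34, DMAP, PhMe, 23 °C
Reagents that add atoms: none
Why: Yamaguchi esterification acylates the only free hydroxyl (C1–OH) through the mixed anhydride without epimerising C4 or C1, giving the seco compound that carries both the radical precursor and the acceptor.

Step 21
Reactants: 36 seco iodo-enone from step 20
Product: 39 tris-O-TBS 2-(trimethylsilyl)ethyl ester of the target macrocycle, via primary alkyl radical 37 (not isolated), via α-keto radical 38 (not isolated)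
Conditions: Bu3SnH (1.5 equiv), AIBN (0.3 equiv), added by syringe pump over 12 h to 36 (1.5 mM) in degassed PhH, 80 °C
Reagents that add atoms: none
Why: tin-hydride-mediated radical macrocyclisation (endo Giese addition of an ω-iodoalkyl chain to a vinyl ketone), in which the nucleophilic primary C8 radical adds to the unsubstituted enone terminus faster than to the hindered dienoate or than H-transfer at high dilution and the α-keto radical is then reduced, forms C8–C9 and the 28-membered ring without creating or disturbing any stereocentre.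

Step 22
Reactants: 39 protected macrocycle from step 21
Product: 40 CNP0182412.1 (target)
Conditions: TBAF (15 equiv), AcOH (7 equiv), THF, 23 → 40 °C; pH 4 buffer work-up
Reagents that add atoms: none
Why: buffered fluoride removes the three TBS ethers and cleaves the 2-(trimethylsilyl)ethyl ester by β-elimination in one operation, and the carboxylate form prevents δ-lactonisation onto C22–OH.

**Compound list**
1 | tert-butyl(but-3-en-1-yloxy)dimethylsilane | C=CCCO[Si](C)(C)C(C)(C)C | starting material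
2 | bromoethene | C=CBr | starting material
3 | dimethyl{(2S)-4-[(tert-butyldimethylsilyl)oxy]-2-methylbutyl}alane | C[Al](C)C[C@@H](C)CCO[Si](C)(C)C(C)(C)C | intermediate
4 | (R)-tert-butyldimethyl[(3-methylhex-5-en-1-yl)oxy]silane | C=CC[C@@H](C)CCO[Si](C)(C)C(C)(C)C | intermediate
5 | dimethyl{(2S,4R)-6-[(tert-butyldimethylsilyl)oxy]-2,4-dimethylhexyl}alane | C[Al](C)C[C@@H](C)C[C@@H](C)CCO[Si](C)(C)C(C)(C)C | intermediate
6 | (2S,4R)-6-[(tert-butyldimethylsilyl)oxy]-2,4-dimethylhexan-1-ol | OC[C@@H](C)C[C@@H](C)CCO[Si](C)(C)C(C)(C)C | intermediate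
7 | (2S,4R)-6-[(tert-butyldimethylsilyl)oxy]-2,4-dimethylhexanoic acid | OC(=O)[C@@H](C)C[C@@H](C)CCO[Si](C)(C)C(C)(C)C | intermediate
8 | (2S,4R)-6-iodo-2,4-dimethylhexanoic acid | OC(=O)[C@@H](C)C[C@@H](C)CCI | intermediate
9 | hex-5-enoyl chloride | C=CCCCC(=O)Cl | starting material
10 | N-methoxy-N-methylhex-5-enamide | C=CCCCC(=O)N(C)OC | intermediate
11 | (E)-1,4-dibromobut-2-ene | BrC/C=C/CBr | starting material
12 | (E)-7-bromo-N-methoxy-N-methylhept-5-enamide | CON(C)C(=O)CCC/C=C/CBr | intermediate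
13 | (R)-5-ethyl-N-methoxy-N-methylhept-6-enamide | CON(C)C(=O)CCC[C@@H](CC)C=C | intermediate
14 | (E)-but-2-enal | C/C=C/C=O | starting material
15 | (5R,6E)-5-ethyl-N-methoxy-N-methyl-8-oxooct-6-enamide | CON(C)C(=O)CCC[C@@H](CC)/C=C/C=O | intermediate
16 | (5R,6E)-9,9-dibromo-5-ethyl-N-methoxy-N-methylnona-6,8-dienamide | CON(C)C(=O)CCC[C@@H](CC)/C=C/C=C(Br)Br | intermediate
17 | (S)-4-chloro-3-hydroxybutanenitrile | N#CC[C@H](O)CCl | starting material
18 | (S)-4-azido-3-hydroxybutanenitrile | N#CC[C@H](O)CN=[N+]=[N-] | intermediate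
19 | (S)-4-azido-3-[(tert-butyldimethylsilyl)oxy]butanenitrile | N#CC[C@H](O[Si](C)(C)C(C)(C)C)CN=[N+]=[N-] | intermediate
20 | (S)-4-azido-3-[(tert-butyldimethylsilyl)oxy]butanal | O=CC[C@H](O[Si](C)(C)C(C)(C)C)CN=[N+]=[N-] | intermediate
21 | allyl(chloro)dimethylsilane | C=CC[Si](C)(C)Cl | starting material
22 | allyl(diisopropylamino)dimethylsilane | C=CC[Si](C)(C)N(C(C)C)C(C)C | intermediate
23 | (E)-{3-[(diisopropylamino)dimethylsilyl]allyl}lithium | [Li]C/C=C/[Si](C)(C)N(C(C)C)C(C)C | intermediate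
24 | {(E)-3-[(diisopropylamino)dimethylsilyl]allyl}bis[(1S,2R,3S,5S)-isopinocampheyl]borane | CC(C)N(C(C)C)[Si](C)(C)/C=C/CB([C@H]1C[C@H]2C[C@@H]([C@@H]1C)C2(C)C)[C@H]1C[C@H]2C[C@@H]([C@@H]1C)C2(C)C | intermediate
25 | O-(diisopinocampheylboryl) adduct: (3R,4S,6S)-7-azido-6-(TBSO)-3-[(diisopropylamino)dimethylsilyl]hept-1-en-4-yl borinate | C=C[C@@H]([Si](C)(C)N(C(C)C)C(C)C)[C@@H](OB([C@H]1C[C@H]2C[C@@H]([C@@H]1C)C2(C)C)[C@H]1C[C@H]2C[C@@H]([C@@H]1C)C2(C)C)C[C@H](O[Si](C)(C)C(C)(C)C)CN=[N+]=[N-] | intermediate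
26 | (3R,4S,6S)-7-azido-6-[(tert-butyldimethylsilyl)oxy]hept-1-ene-3,4-diol | C=C[C@@H](O)[C@@H](O)C[C@H](O[Si](C)(C)C(C)(C)C)CN=[N+]=[N-] | intermediate
27 | (3R,4S,6S)-7-azido-3,4,6-tris[(tert-butyldimethylsilyl)oxy]hept-1-ene | C=C[C@@H](O[Si](C)(C)C(C)(C)C)[C@@H](O[Si](C)(C)C(C)(C)C)C[C@H](O[Si](C)(C)C(C)(C)C)CN=[N+]=[N-] | intermediate
28 | (S)-2-hydroxypentanoic acid | CCC[C@H](O)C(=O)O | starting material
29 | (2S,4S,5R)-2,4,5-tris[(tert-butyldimethylsilyl)oxy]hept-6-en-1-amine | C=C[C@@H](O[Si](C)(C)C(C)(C)C)[C@@H](O[Si](C)(C)C(C)(C)C)C[C@H](O[Si](C)(C)C(C)(C)C)CN | intermediate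
30 | (2S)-2-hydroxy-N-[(2S,4S,5R)-2,4,5-tris[(tert-butyldimethylsilyl)oxy]hept-6-en-1-yl]pentanamide | C=C[C@@H](O[Si](C)(C)C(C)(C)C)[C@@H](O[Si](C)(C)C(C)(C)C)C[C@H](O[Si](C)(C)C(C)(C)C)CNC(=O)[C@@H](O)CCC | intermediate
31 | 9-BBN adduct of 30: B-alkyl-9-borabicyclo[3.3.1]nonane at C20, C1 hydroxyl as its 9-BBN borinate | C1CCC2CCCC1B2CC[C@@H](O[Si](C)(C)C(C)(C)C)[C@@H](O[Si](C)(C)C(C)(C)C)C[C@H](O[Si](C)(C)C(C)(C)C)CNC(=O)[C@@H](OB1C2CCCC1CCC2)CCC | intermediate
32 | (2S)-N-[(2S,4S,5R,8Z,10E,12R)-8-bromo-2,4,5-tris[(tert-butyldimethylsilyl)oxy]-12-ethyl-16-[methoxy(methyl)amino]-16-oxohexadeca-8,10-dien-1-yl]-2-hydroxypentanamide | CON(C)C(=O)CCC[C@@H](CC)/C=C/C=C(\Br)CC[C@@H](O[Si](C)(C)C(C)(C)C)[C@@H](O[Si](C)(C)C(C)(C)C)C[C@H](O[Si](C)(C)C(C)(C)C)CNC(=O)[C@@H](O)CCC | intermediate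
33 | 2-(trimethylsilyl)ethyl (2Z,4E,6R)-6-ethyl-10-[methoxy(methyl)amino]-10-oxo-2-[(3R,4S,6S)-3,4,6-tris(TBSO)-7-{[(2S)-2-hydroxypentanoyl]amino}heptyl]deca-2,4-dienoate | CON(C)C(=O)CCC[C@@H](CC)/C=C/C=C(\C(=O)OCC[Si](C)(C)C)CC[C@@H](O[Si](C)(C)C(C)(C)C)[C@@H](O[Si](C)(C)C(C)(C)C)C[C@H](O[Si](C)(C)C(C)(C)C)CNC(=O)[C@@H](O)CCC | intermediate
34 | 2-(trimethylsilyl)ethyl (2Z,4E,6R)-6-ethyl-10-oxo-2-[(3R,4S,6S)-3,4,6-tris(TBSO)-7-{[(2S)-2-hydroxypentanoyl]amino}heptyl]dodeca-2,4,11-trienoate | C=CC(=O)CCC[C@@H](CC)/C=C/C=C(\C(=O)OCC[Si](C)(C)C)CC[C@@H](O[Si](C)(C)C(C)(C)C)[C@@H](O[Si](C)(C)C(C)(C)C)C[C@H](O[Si](C)(C)C(C)(C)C)CNC(=O)[C@@H](O)CCC | intermediate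
35 | (2S,4R)-6-iodo-2,4-dimethylhexanoic 2,4,6-trichlorobenzoic anhydride | O=C(OC(=O)[C@@H](C)C[C@@H](C)CCI)c1c(Cl)cc(Cl)cc1Cl | intermediate
36 | seco iodo-enone: 34 esterified at the pentanoyl C2 hydroxyl by (2S,4R)-6-iodo-2,4-dimethylhexanoic acid | C=CC(=O)CCC[C@@H](CC)/C=C/C=C(\C(=O)OCC[Si](C)(C)C)CC[C@@H](O[Si](C)(C)C(C)(C)C)[C@@H](O[Si](C)(C)C(C)(C)C)C[C@H](O[Si](C)(C)C(C)(C)C)CNC(=O)[C@H](CCC)OC(=O)[C@@H](C)C[C@@H](C)CCI | intermediate
37 | primary C8 radical derived from 36 | C=CC(=O)CCC[C@@H](CC)/C=C/C=C(\C(=O)OCC[Si](C)(C)C)CC[C@@H](O[Si](C)(C)C(C)(C)C)[C@@H](O[Si](C)(C)C(C)(C)C)C[C@H](O[Si](C)(C)C(C)(C)C)CNC(=O)[C@H](CCC)OC(=O)[C@@H](C)C[C@@H](C)C[CH2] | intermediate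
38 | macrocyclic C10 (α-keto) radical | CCC[C@@H]1OC(=O)[C@@H](C)C[C@@H](C)CCC[CH]C(=O)CCC[C@@H](CC)/C=C/C=C(\C(=O)OCC[Si](C)(C)C)CC[C@@H](O[Si](C)(C)C(C)(C)C)[C@@H](O[Si](C)(C)C(C)(C)C)C[C@H](O[Si](C)(C)C(C)(C)C)CNC1=O | intermediate
39 | target macrocycle as its 22,23,25-tris-O-TBS ether and 2-(trimethylsilyl)ethyl ester | CCC[C@@H]1OC(=O)[C@@H](C)C[C@@H](C)CCCCC(=O)CCC[C@@H](CC)/C=C/C=C(\C(=O)OCC[Si](C)(C)C)CC[C@@H](O[Si](C)(C)C(C)(C)C)[C@@H](O[Si](C)(C)C(C)(C)C)C[C@H](O[Si](C)(C)C(C)(C)C)CNC1=O | intermediate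
40 | CNP0182412.1 (1S,4S,6S,15R,22R,23S,25S; 16E,18Z) | CCC[C@@H]1OC(=O)[C@@H](C)C[C@@H](C)CCCCC(=O)CCC[C@@H](CC)/C=C/C=C(\C(=O)O)CC[C@@H](O)[C@@H](O)C[C@H](O)CNC1=O | target

**Totals and risk**
Total step count: 22. Longest linear sequence: 12 steps (17 → 40 through steps 10–12 and 14–22).

Most likely to fail:

Step 21 (radical macrocyclisation). The 28-membered closure competes with direct reduction of the C8 radical, oligomerisation and addition to the dienoate. Fallback: setting out from 34 and 8, the same radical C8–C9 bond is made intermolecularly (8 in excess, (Me3Si)3SiH, AIBN, PhH, 80 °C, 0.1 M) to give the seco hydroxy acid F1. F1 is then closed at the O2–C3 ester bond by Yamaguchi macrolactonisation at high dilution and comes back to the route at 39.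

Step 17 (trans-selective B-alkyl Suzuki mono-coupling of the dibromodiene). Double coupling, alkyne formation by dehydrobromination, or slow transmetalation next to the borylated hydroxyl could erode yield and geometry. Fallback: setting out from 15, an (E)-selective bromo-olefination (Horner–Wadsworth–Emmons with 2-(trimethylsilyl)ethyl bromo[bis(2,2,2-trifluoroethoxy)phosphoryl]acetate, KHMDS, 18-crown-6, THF, −78 °C) gives the (E)-α-bromo dienoate F2, which has a single C–Br bond and the ester already in place. Coupling F2 with borane 31 (from 30) under the step 17 palladium conditions comes back to the route at 33 and bypasses 16, 32 and the carbonylation.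

Step 20 (esterification in the presence of the vinyl ketone and the alkyl iodide). DMAP or the alcohol may add to the enone, or the enone may polymerise. Fallback: setting out from 33, the Yamaguchi esterification with 8 is run before the enone exists, giving the Weinreb-amide iodo ester F3. The vinyl ketone is then unveiled last with CH2=CHMgBr (THF, −78 → −40 °C), which comes back to the route at 36.

**Further compounds**
F1 | step 21 | seco hydroxy acid: C8–C9-linked ketone with free C3 carboxylic acid and free C1 hydroxyl (tris-TBS, TMSE ester) | OC(=O)[C@@H](C)C[C@@H](C)CCCCC(=O)CCC[C@@H](CC)/C=C/C=C(\C(=O)OCC[Si](C)(C)C)CC[C@@H](O[Si](C)(C)C(C)(C)C)[C@@H](O[Si](C)(C)C(C)(C)C)C[C@H](O[Si](C)(C)C(C)(C)C)CNC(=O)[C@@H](O)CCC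
F2 | step 17 | 2-(trimethylsilyl)ethyl (2E,4E,6R)-2-bromo-6-ethyl-10-[methoxy(methyl)amino]-10-oxodeca-2,4-dienoate | CON(C)C(=O)CCC[C@@H](CC)/C=C/C=C(\C(=O)OCC[Si](C)(C)C)Br
F3 | step 20 | Weinreb-amide iodo ester: 33 esterified at the pentanoyl C2 hydroxyl by (2S,4R)-6-iodo-2,4-dimethylhexanoic acid | CON(C)C(=O)CCC[C@@H](CC)/C=C/C=C(\C(=O)OCC[Si](C)(C)C)CC[C@@H](O[Si](C)(C)C(C)(C)C)[C@@H](O[Si](C)(C)C(C)(C)C)C[C@H](O[Si](C)(C)C(C)(C)C)CNC(=O)[C@H](CCC)OC(=O)[C@@H](C)C[C@@H](C)CCI
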